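The readings are calculated for an exercise, and the scatter is random.

1. Z in Monday's run, the flask asked about followed so far, stands at 11.2 %, 10.8 % and 13.0 % in its last readings, which is 18.9 mM on average, while G still reads 38.1 %.

- Monday's: G 0.081 M; X 0.081 M; E 0.0891 M; D 0.29 mM; the very flask that is asked about, followed so far
- flask: G 0.081 M; E 0.0891 M; D 0.29 mM; X 0.081 M; time 25 min

- Monday's (time / min: G / %, Z / %): 0.667: 47.8, 2.3; 2.00: 46.8, 3.1; 4.00: 39.9, 8.4; 5.00: 37.3, 11.2; 8.00: 38.4, 10.8; 10.0: 38.1, 13.0

(scatter of a reading: 1 percentage point)

1. at 25 min, what has stopped the reaction, if anything has (for what has run out or reacted, a solid counts together with what of it has only dissolved) (it is still moving / no working catalyst is left / all of G has reacted / L has run out first)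
2. share of the G and X together used up at 25 min
3. Z at 25 min, in percent of the G and X together charged

- D is single-handed; G and X are mirror images of each other, charged as a racemate, each of them at the stated concentration
- as a solid, counted per litre of solution: E
- the analysis behind the earlier runs scatters by 1 percentage point, standard deviation
- at the start none of E is in solution
- the reaction counts as stopped when no species that holds the G and X together changes by six tenths of a point or more over the second half of the time

2. The stall in Monday's run, with G present, is read here in one of two ways: D has died, or L has stopped coming. My own reckoning takes the second, as a judgement the readings cannot prove. Two rates then count: L passing into Z, taken as proportional to [D], and L leaving by every other way.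

3. If L has stopped coming, the plateau reading over the charge of E, 0.0891 M, gives the share of E reaching Z as 21.2 %, a reading with the scatter of the analysis. The capture odds, a branching ratio of the first rate to the second, are then 0.269, less than one.

4. My reckoning therefore has L no longer coming and Z held near 11.7 % at 25 min. X is unread, so it gives no conversion.

The forecast says no working catalyst is left, with conversion 14.5 % and Z 13.5 %, on the ground that “The likeliest cause is catalyst death”. It differs from my reckoning on the stop, and its Z stands above mine.

5. The flask's answer on the stop is that L has run out first, with 0 M of L at 25.0 min, conversion 15.3 % and Z 11.5 %.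

    L + D + G → D + Z (k = 810 L² mol⁻² s⁻¹)
    L + D + X → D + J (k = 250 L² mol⁻² s⁻¹)
    E ⇌ L, rate k3*(cs3 - [L]) while solid is left; crystals form when [L] > cs3 (solubility = 4.20 mM, k = 0.860 s⁻¹)
    L → Q (k = 0.0580 s⁻¹)

At 25.0 min, D stands at 100 % of its charge and E, the limiting reagent, at 0 %. L has turned over 39.7 % into Q, more than the 11.5 % into Z, so these turnovers put the flask's capture odds at 0.263.

In the neighbour flask with 7.2 × 10⁻⁴ M of D, the odds, if taken as proportional to [D], are 0.668, which gives an estimated Z of 22.0 %. The computed neighbour gives 18.9 %, less than that.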